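## Retrosynthetic overview

1. Locants: side chain C1'–C15' counted from the benzylic CH2; ring A = C1(OH), C2(CH3), C3, C4(OH), C5, C6(bearing C1'). The last C–C bond made is C6–C1', joining the arene (bought as 2-methyl-1,4-benzoquinone) to the complete C20 chain (as its C1' allylstannane).
2. Enabling feature: ring A carries oxygen on C1 and C4 (para), so it is the reduced form of a quinone. At the quinone level C6 is the β-carbon of the O4=C4–C5=C6 enone and is electrophilic; this reversed polarity lets it bond to the nucleophilic C1' in a redox-neutral allylation that returns the aromatic hydroquinone without phenol protection.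
3. Chain, west end: C4'–C5' by catalytic enantioselective vinylogous Mukaiyama aldol of a C15 enal with a 3-methylbut-2-enoate dienolate (sets 5'S and the 2'E olefin); then ester → allylic chloride → stannane, and C5' acetylation.
4. Chain, east end, from geranyl acetate: SeO2 oxidation to the C12' aldehyde, Brown allylation (12'S), cross-metathesis to the prenyl terminus, ent-Shi epoxidation (14'S) and acid-catalysed 5-endo epoxide opening at C15' by the C12' hydroxyl.
5. Ring order: the oxolane (O–C12'–C13'–C14'–C15') is the only ring constructed (step 4); ring A is re-aromatised, not built, in the key step.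

Key step: step 14

Assumption: the absolute sense of induction of the three reagent-controlled steps (2, 4 and 9) is assigned by analogy with closely related substrates; if a step showed the opposite sense, the mirror-image reagent or catalyst would be used.

## Route

Step 1
Reactants: 1 geranyl acetate [(2E)-3,7-dimethylocta-2,6-dien-1-yl acetate]
Product: 3 (2E,6E)-3,7-dimethyl-8-oxoocta-2,6-dien-1-yl acetate, via 8-hydroxygeranyl acetate 2 (not isolated)
Conditions: SeO2 (0.1 equiv), t-BuOOH (3 equiv), salicylic acid (0.1 equiv), CH2Cl2, 23 °C; crude product, then MnO2 (excess), CH2Cl2, 23 °C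
Reagents that add atoms: tert-butyl hydroperoxide, CC(C)(C)OO
Why: SeO2-catalysed allylic oxidation (ene reaction then [2,3]-shift) should attack the (E)-methyl group of the electron-rich distal olefin of a geranyl ester selectively, and MnO2 oxidises only the resulting allylic alcohol, so the (2E,6E)-enal should form with the acetate untouched.

Step 2
Reactants: 3 (2E,6E)-3,7-dimethyl-8-oxoocta-2,6-dien-1-yl acetate
Product: 4 (2E,6E,8S)-8-hydroxy-3,7-dimethylundeca-2,6,10-trien-1-yl acetate
Conditions: (−)-Ipc2B(allyl) (from (+)-α-pinene, 1.3 equiv), Et2O, −100 → −78 °C; then NaBO3·4H2O, THF/H2O, 23 °C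
Reagents that add atoms: (−)-B-allyldiisopinocampheylborane, C=CCB([C@H]1[C@H](C)[C@H]2C[C@@H](C1)C2(C)C)[C@H]1[C@H](C)[C@H]2C[C@@H](C1)C2(C)C
Why: Brown allylboration through a closed chair transition state should deliver the allyl group to the Si face of the α-methyl enal, setting C12' (C8 of 4) as S under reagent control, and the mild perborate work-up spares the acetate.

Step 3
Reactants: 4 (2E,6E,8S)-8-hydroxy-3,7-dimethylundeca-2,6,10-trien-1-yl acetate
Product: 5 (2E,6E,8S)-8-hydroxy-3,7,11-trimethyldodeca-2,6,10-trien-1-yl acetate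
Conditions: second-generation Grubbs catalyst RuCl2(=CHPh)(PCy3)(H2IMes) (5 mol %), 2-methylbut-2-ene/CH2Cl2, 40 °C
Reagents that add atoms: 2-methylbut-2-ene, CC=C(C)C
Why: Olefin cross-metathesis of the only monosubstituted olefin with excess 2-methylbut-2-ene should turn the allyl group into the prenyl group, the trisubstituted olefins and the free alcohol being inert to the catalyst.

Step 4
Reactants: 5 (2E,6E,8S)-8-hydroxy-3,7,11-trimethyldodeca-2,6,10-trien-1-yl acetate
Product: 7 (2E,6E)-7-[(2S,4S)-4-hydroxy-5,5-dimethyloxolan-2-yl]-3-methylocta-2,6-dien-1-yl acetate, via epoxy alcohol 6 (not isolated)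
Conditions: ent-Shi ketone (1,2:4,5-di-O-isopropylidene-β-L-erythro-2,3-hexodiulo-2,6-pyranose, C12H18O6, 0.3 equiv), KHSO5 (as 2KHSO5·KHSO4·K2SO4), K2CO3, Bu4NHSO4, MeCN/CH2(OMe)2/aq. Na2B4O7 buffer, 0 °C; extractive work-up, then camphorsulfonic acid (0.1 equiv), CH2Cl2, 0 °C
Reagents that add atoms: potassium peroxymonosulfate, [K+].[O-]S(=O)(=O)OO
Why: Shi asymmetric epoxidation (chiral dioxirane, spiro transition state) should epoxidise the most electron-rich and least hindered olefin, the prenyl terminus, to the (S)-epoxide with the L-series ketone (the other two olefins carry allylic oxygen and are deactivated), and acid then triggers a stereospecific 5-endo opening at the tertiary carbon C15' by the C12' hydroxyl, closing the oxolane with C12' and C14' unchanged and therefore cis.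

Step 5
Reactants: 7 (2E,6E)-7-[(2S,4S)-4-hydroxy-5,5-dimethyloxolan-2-yl]-3-methylocta-2,6-dien-1-yl acetate
Product: 8 (2E,6E)-7-[(2S,4S)-5,5-dimethyl-4-(triethylsilyloxy)oxolan-2-yl]-3-methylocta-2,6-dien-1-yl acetate
Conditions: Et3SiOTf (1.2 equiv), 2,6-lutidine (2 equiv), CH2Cl2, −78 °C
Reagents that add atoms: triethylsilyl trifluoromethanesulfonate, CC[Si](CC)(CC)OS(=O)(=O)C(F)(F)F
Why: Silylation of the hindered secondary alcohol with the silyl triflate protects C14'–OH for the Lewis-acid and hydride steps that follow and allows the C5' hydroxyl to be acetylated selectively later.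

Step 6
Reactants: 8 (2E,6E)-7-[(2S,4S)-5,5-dimethyl-4-(triethylsilyloxy)oxolan-2-yl]-3-methylocta-2,6-dien-1-yl acetate
Product: 9 (2E,6E)-7-[(2S,4S)-5,5-dimethyl-4-(triethylsilyloxy)oxolan-2-yl]-3-methylocta-2,6-dien-1-ol
Conditions: K2CO3 (cat.), MeOH, 0 °C
Reagents that add atoms: none
Why: Base-catalysed methanolysis (transesterification) removes the primary allylic acetate while the triethylsilyl ether of the hindered secondary alcohol should be stable under these conditions.

Step 7
Reactants: 9 (2E,6E)-7-[(2S,4S)-5,5-dimethyl-4-(triethylsilyloxy)oxolan-2-yl]-3-methylocta-2,6-dien-1-ol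
Product: 10 (2E,6E)-7-[(2S,4S)-5,5-dimethyl-4-(triethylsilyloxy)oxolan-2-yl]-3-methylocta-2,6-dienal
Conditions: MnO2 (excess), CH2Cl2, 23 °C
Reagents that add atoms: none
Why: MnO2 oxidation of the primary allylic alcohol should give the (E)-enal chemoselectively and without over-oxidation.

Step 8
Reactants: 11 ethyl 3-methylbut-2-enoate
Product: 12 tert-butyl{[(1Z)-1-ethoxy-3-methylbuta-1,3-dien-1-yl]oxy}dimethylsilane (drawn as the 1Z isomer; the ketene acetal geometry does not affect the outcome)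
Conditions: LiN(i-Pr)2, THF, −78 °C; then t-BuMe2SiCl, DMPU, −78 → 0 °C
Reagents that add atoms: tert-butyl(chloro)dimethylsilane, CC(C)(C)[Si](C)(C)Cl
Why: Kinetic γ-deprotonation of the unsaturated ester and O-silylation of the extended enolate (silyl ketene acetal formation) should give the silyl dienol ether.

Step 9
Reactants: 10 (2E,6E)-7-[(2S,4S)-5,5-dimethyl-4-(triethylsilyloxy)oxolan-2-yl]-3-methylocta-2,6-dienal; 12 tert-butyl{[(1Z)-1-ethoxy-3-methylbuta-1,3-dien-1-yl]oxy}dimethylsilane
Product: 13 ethyl (2E,5S,6E,10E)-5-hydroxy-3,7-dimethyl-11-[(2S,4S)-5,5-dimethyl-4-(triethylsilyloxy)oxolan-2-yl]dodeca-2,6,10-trienoate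
Conditions: SiCl4 (1.2 equiv), (S,S)-bisphosphoramide catalyst [pentane-1,5-diyl-linked bis(N-methyl phosphoramide) of (S)-N,N'-dimethyl-1,1'-binaphthyl-2,2'-diamine, C51H52N6O2P2, 5 mol %], i-Pr2NEt (0.1 equiv), CH2Cl2, −78 °C; cold aqueous buffer quench
Reagents that add atoms: none
Why: In this catalytic enantioselective vinylogous Mukaiyama aldol addition the chiral phosphoramide-bound trichlorosilyl cation activates the aldehyde, the dienolate should react at its γ-carbon through an open transition state on the aldehyde Si face to set C5' as S under catalyst control, and the s-trans dienolate should translate into the (2E)-enoate.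

Step 10
Reactants: 13 ethyl (2E,5S,6E,10E)-5-hydroxy-3,7-dimethyl-11-[(2S,4S)-5,5-dimethyl-4-(triethylsilyloxy)oxolan-2-yl]dodeca-2,6,10-trienoate
Product: 14 (2E,5S,6E,10E)-3,7-dimethyl-11-[(2S,4S)-5,5-dimethyl-4-(triethylsilyloxy)oxolan-2-yl]dodeca-2,6,10-triene-1,5-diol
Conditions: i-Bu2AlH (3.5 equiv), CH2Cl2, −78 °C; aq. KNaC4H4O6 work-up
Reagents that add atoms: none
Why: Hydride 1,2-reduction of the α,β-unsaturated ester with i-Bu2AlH at low temperature should give the allylic alcohol without touching the olefins or the silyl ether.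

Step 11
Reactants: 14 (2E,5S,6E,10E)-3,7-dimethyl-11-[(2S,4S)-5,5-dimethyl-4-(triethylsilyloxy)oxolan-2-yl]dodeca-2,6,10-triene-1,5-diol
Product: 15 (2E,5S,6E,10E)-1-chloro-3,7-dimethyl-11-[(2S,4S)-5,5-dimethyl-4-(triethylsilyloxy)oxolan-2-yl]dodeca-2,6,10-trien-5-ol
Conditions: MeSO2Cl (1.1 equiv), 2,4,6-collidine, LiCl, DMF, −20 → 0 °C
Reagents that add atoms: lithium chloride, [Li+].[Cl-]
Why: Mesylation of the less hindered primary allylic hydroxyl and in situ SN2 displacement by chloride should convert it selectively into the allylic chloride with retention of the 2E geometry, the more hindered secondary C5' hydroxyl reacting much more slowly at low temperature.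

Step 12
Reactants: 15 (2E,5S,6E,10E)-1-chloro-3,7-dimethyl-11-[(2S,4S)-5,5-dimethyl-4-(triethylsilyloxy)oxolan-2-yl]dodeca-2,6,10-trien-5-ol
Product: 16 (2E,5S,6E,10E)-3,7-dimethyl-11-[(2S,4S)-5,5-dimethyl-4-(triethylsilyloxy)oxolan-2-yl]-1-(tributylstannyl)dodeca-2,6,10-trien-5-ol
Conditions: Bu3SnLi (2.2 equiv, from Bu3SnH and LiN(i-Pr)2), THF, −78 °C; H2O quench
Reagents that add atoms: tributylstannyllithium, [Li][Sn](CCCC)(CCCC)CCCC
Why: SN2 displacement of the primary allylic chloride by the stannyl anion (the first equivalent only deprotonates the C5' hydroxyl, which is thereby protected as its alkoxide) should give the α-linked allylstannane with retention of olefin geometry, as in the preparation of geranyl- and polyprenylstannanes.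

Step 13
Reactants: 16 (2E,5S,6E,10E)-3,7-dimethyl-11-[(2S,4S)-5,5-dimethyl-4-(triethylsilyloxy)oxolan-2-yl]-1-(tributylstannyl)dodeca-2,6,10-trien-5-ol
Product: 17 (2E,5S,6E,10E)-3,7-dimethyl-11-[(2S,4S)-5,5-dimethyl-4-(triethylsilyloxy)oxolan-2-yl]-1-(tributylstannyl)dodeca-2,6,10-trien-5-yl acetate
Conditions: Ac2O, Et3N, DMAP (cat.), CH2Cl2, 0 °C
Reagents that add atoms: acetic anhydride, CC(=O)OC(C)=O
Why: DMAP-catalysed acylation of the only free hydroxyl should install the C5' acetate with retention of configuration under non-acidic conditions that an allylstannane tolerates.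

Step 14
Reactants: 17 (2E,5S,6E,10E)-3,7-dimethyl-11-[(2S,4S)-5,5-dimethyl-4-(triethylsilyloxy)oxolan-2-yl]-1-(tributylstannyl)dodeca-2,6,10-trien-5-yl acetate; 18 2-methyl-1,4-benzoquinone
Product: 19 (2E,5S,6E,10E)-1-(2,5-dihydroxy-3-methylphenyl)-3,7-dimethyl-11-[(2S,4S)-5,5-dimethyl-4-(triethylsilyloxy)oxolan-2-yl]dodeca-2,6,10-trien-5-yl acetate
Conditions: 18 (1.0 equiv), BF3·OEt2 (2 equiv), CH2Cl2, −78 °C, 15 min; then 17 (1.05 equiv) added dropwise, −78 °C; pH 7 buffer quench, work-up under Ar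
Reagents that add atoms: none
Why: BF3 should bind the more Lewis-basic and unhindered O4 of 18 (the carbonyl conjugated with the methyl-bearing C2=C3 bond), which makes C6, the β-carbon of the O4=C4–C5=C6 enone, the electrophilic site; the allylstannane attacks there through its unsubstituted terminus C1' (SE2-type conjugate allylation with loss of the stannyl group as Bu3SnF), and the boron-bound cyclohexenedione tautomerises to the aromatic hydroquinone, so C–C bond formation and return to the hydroquinone oxidation level occur in one redox-neutral operation without phenol protection. The closest known reaction type is the BF3-mediated allylation of methyl-substituted benzoquinones and naphthoquinones with prenyl- and polyprenylstannanes, which gives linear (α) products with retention of the (E)-olefin. No ring is closed and no stereocentre is formed; C5', C12' and C14' are not touched. The step needs regioselectivity for C6 over C5 and C3 (the C2 methyl group directs the Lewis acid to O4 and shields C3), α- over γ-selectivity with retention of the 2'E geometry (the γ-carbon C3' is fully substituted and the temperature is low), and chemoselectivity for the allylstannane over the other two trisubstituted olefins, the allylic acetate and the silyl ether (the C–Sn-activated olefin is far more nucleophilic, and BF3 is pre-complexed with the quinone at −78 °C).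

Step 15
Reactants: 19 (2E,5S,6E,10E)-1-(2,5-dihydroxy-3-methylphenyl)-3,7-dimethyl-11-[(2S,4S)-5,5-dimethyl-4-(triethylsilyloxy)oxolan-2-yl]dodeca-2,6,10-trien-5-yl acetate
Product: 20 (2E,5S,6E,10E)-1-(2,5-dihydroxy-3-methylphenyl)-11-[(2S,4S)-4-hydroxy-5,5-dimethyloxolan-2-yl]-3,7-dimethyldodeca-2,6,10-trien-5-yl acetate (CNP0227918.2)
Conditions: HF·pyridine, pyridine, THF, 0 °C, under Ar
Reagents that add atoms: none
Why: Fluoride-mediated desilylation with buffered HF·pyridine should remove the triethylsilyl ether without affecting the acetate, the air-sensitive hydroquinone or the acid-sensitive prenylated phenol.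

## Compound list

1 | geranyl acetate, (2E)-3,7-dimethylocta-2,6-dien-1-yl acetate | CC(=O)OC/C=C(\C)CCC=C(C)C | starting material
2 | (2E,6E)-8-hydroxy-3,7-dimethylocta-2,6-dien-1-yl acetate (8-hydroxygeranyl acetate) | CC(=O)OC/C=C(\C)CC/C=C(\C)CO | intermediate
3 | (2E,6E)-3,7-dimethyl-8-oxoocta-2,6-dien-1-yl acetate | CC(=O)OC/C=C(\C)CC/C=C(\C)C=O | intermediate
4 | (2E,6E,8S)-8-hydroxy-3,7-dimethylundeca-2,6,10-trien-1-yl acetate | CC(=O)OC/C=C(\C)CC/C=C(\C)[C@@H](O)CC=C | intermediate
5 | (2E,6E,8S)-8-hydroxy-3,7,11-trimethyldodeca-2,6,10-trien-1-yl acetate | CC(=O)OC/C=C(\C)CC/C=C(\C)[C@@H](O)CC=C(C)C | intermediate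
6 | (2E,6E,8S)-9-[(2S)-3,3-dimethyloxiran-2-yl]-8-hydroxy-3,7-dimethylnona-2,6-dien-1-yl acetate | CC(=O)OC/C=C(\C)CC/C=C(\C)[C@@H](O)C[C@@H]1OC1(C)C | intermediate
7 | (2E,6E)-7-[(2S,4S)-4-hydroxy-5,5-dimethyloxolan-2-yl]-3-methylocta-2,6-dien-1-yl acetate | CC(=O)OC/C=C(\C)CC/C=C(\C)[C@@H]1C[C@H](O)C(C)(C)O1 | intermediate
8 | (2E,6E)-7-[(2S,4S)-5,5-dimethyl-4-(triethylsilyloxy)oxolan-2-yl]-3-methylocta-2,6-dien-1-yl acetate | CC(=O)OC/C=C(\C)CC/C=C(\C)[C@@H]1C[C@H](O[Si](CC)(CC)CC)C(C)(C)O1 | intermediate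
9 | (2E,6E)-7-[(2S,4S)-5,5-dimethyl-4-(triethylsilyloxy)oxolan-2-yl]-3-methylocta-2,6-dien-1-ol | OC/C=C(\C)CC/C=C(\C)[C@@H]1C[C@H](O[Si](CC)(CC)CC)C(C)(C)O1 | intermediate
10 | (2E,6E)-7-[(2S,4S)-5,5-dimethyl-4-(triethylsilyloxy)oxolan-2-yl]-3-methylocta-2,6-dienal | O=C/C=C(\C)CC/C=C(\C)[C@@H]1C[C@H](O[Si](CC)(CC)CC)C(C)(C)O1 | intermediate
11 | ethyl 3-methylbut-2-enoate | CCOC(=O)C=C(C)C | starting material
12 | tert-butyl{[(1Z)-1-ethoxy-3-methylbuta-1,3-dien-1-yl]oxy}dimethylsilane | CCO/C(=C/C(C)=C)O[Si](C)(C)C(C)(C)C | intermediate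
13 | ethyl (2E,5S,6E,10E)-5-hydroxy-3,7-dimethyl-11-[(2S,4S)-5,5-dimethyl-4-(triethylsilyloxy)oxolan-2-yl]dodeca-2,6,10-trienoate | CCOC(=O)/C=C(\C)C[C@H](O)/C=C(\C)CC/C=C(\C)[C@@H]1C[C@H](O[Si](CC)(CC)CC)C(C)(C)O1 | intermediate
14 | (2E,5S,6E,10E)-3,7-dimethyl-11-[(2S,4S)-5,5-dimethyl-4-(triethylsilyloxy)oxolan-2-yl]dodeca-2,6,10-triene-1,5-diol | OC/C=C(\C)C[C@H](O)/C=C(\C)CC/C=C(\C)[C@@H]1C[C@H](O[Si](CC)(CC)CC)C(C)(C)O1 | intermediate
15 | (2E,5S,6E,10E)-1-chloro-3,7-dimethyl-11-[(2S,4S)-5,5-dimethyl-4-(triethylsilyloxy)oxolan-2-yl]dodeca-2,6,10-trien-5-ol | ClC/C=C(\C)C[C@H](O)/C=C(\C)CC/C=C(\C)[C@@H]1C[C@H](O[Si](CC)(CC)CC)C(C)(C)O1 | intermediate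
16 | (2E,5S,6E,10E)-3,7-dimethyl-11-[(2S,4S)-5,5-dimethyl-4-(triethylsilyloxy)oxolan-2-yl]-1-(tributylstannyl)dodeca-2,6,10-trien-5-ol | CCCC[Sn](CCCC)(CCCC)C/C=C(\C)C[C@H](O)/C=C(\C)CC/C=C(\C)[C@@H]1C[C@H](O[Si](CC)(CC)CC)C(C)(C)O1 | intermediate
17 | (2E,5S,6E,10E)-3,7-dimethyl-11-[(2S,4S)-5,5-dimethyl-4-(triethylsilyloxy)oxolan-2-yl]-1-(tributylstannyl)dodeca-2,6,10-trien-5-yl acetate | CCCC[Sn](CCCC)(CCCC)C/C=C(\C)C[C@H](OC(C)=O)/C=C(\C)CC/C=C(\C)[C@@H]1C[C@H](O[Si](CC)(CC)CC)C(C)(C)O1 | intermediate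
18 | 2-methyl-1,4-benzoquinone (2-methylcyclohexa-2,5-diene-1,4-dione) | CC1=CC(=O)C=CC1=O | starting material
19 | (2E,5S,6E,10E)-1-(2,5-dihydroxy-3-methylphenyl)-3,7-dimethyl-11-[(2S,4S)-5,5-dimethyl-4-(triethylsilyloxy)oxolan-2-yl]dodeca-2,6,10-trien-5-yl acetate | CC(=O)O[C@H](/C=C(\C)CC/C=C(\C)[C@@H]1C[C@H](O[Si](CC)(CC)CC)C(C)(C)O1)C/C(C)=C/Cc1cc(O)cc(C)c1O | intermediate
20 | (2E,5S,6E,10E)-1-(2,5-dihydroxy-3-methylphenyl)-11-[(2S,4S)-4-hydroxy-5,5-dimethyloxolan-2-yl]-3,7-dimethyldodeca-2,6,10-trien-5-yl acetate (CNP0227918.2) | CC(=O)O[C@H](/C=C(\C)CC/C=C(\C)[C@@H]1C[C@H](O)C(C)(C)O1)C/C(C)=C/Cc1cc(O)cc(C)c1O | target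

## Step count and risks

Total step count: 15. Longest linear sequence: 14 steps (steps 1–7 and 9–15).

Steps most likely to fail:

Step 14. Complexation of BF3 at O1 instead of O4 would steer the allyl group to C5 (loss of regiocontrol), and the Lewis acid could also ionise the allylic acetate, protodestannylate 17 or close a chroman onto the new prenyl olefin. The fallback makes the same C6–C1' bond with the arene as the nucleophile and sets out from chloro alcohol 15. Acetylation (Ac2O, Et3N, DMAP) should give the chloro acetate F1. Purchased 1-bromo-2,5-dimethoxy-3-methylbenzene (COc1cc(C)c(OC)c(Br)c1) is treated with n-BuLi (THF, −78 °C) and then CuBr·SMe2, and the resulting arylcopper reagent is allylated with F1 in an SN2 reaction; this should give the silyl-protected aryl dimethyl ether F2, the position of the chain being fixed by the bromine. HF·pyridine should then give the hydroxy dimethyl ether F3, and (NH4)2Ce(NO3)6 in MeCN/H2O at 0 °C the benzoquinone F4. Reduction of F4 with aqueous Na2S2O4 comes back to the route at 20.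

Step 4. Competing epoxidation of the C10'=C11' olefin, which carries only one allylic oxygen (loss of chemoselectivity), or insufficient facial selectivity at the prenyl olefin would erode the oxolane synthesis. The fallback sets out from 5. Acetylation of the C12' hydroxyl should give the diacetate F5, in which both internal olefins are deactivated by an allylic ester. ent-Shi epoxidation should then give the epoxy diacetate F6, K2CO3/MeOH the epoxy diol F7, and camphorsulfonic acid should cyclise this to the oxolane diol F8. MnO2 should oxidise only the allylic alcohol to the hydroxy enal F9, and silylation with Et3SiOTf/2,6-lutidine comes back to the route at 10.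

Step 9. Low enantioface selectivity or sluggish addition to the β,β-disubstituted enal, or acid-induced loss of the silyl ether, would compromise C5'. The fallback sets out from 10. Enantioselective propargylation with allenylboronic acid pinacol ester (C=C=CB1OC(C)(C)C(C)(C)O1), catalysed by the enantiomer of 3,3'-bis(2,4,6-triisopropylphenyl)-1,1'-binaphthyl-2,2'-diyl hydrogen phosphate that gives the (S)-carbinol, should give the homopropargylic alcohol F10. Negishi carboalumination (AlMe3, Cp2ZrCl2, CH2Cl2), followed in the same flask by n-BuLi and (CH2O)n, should place the methyl group and the hydroxymethyl group syn across the alkyne and comes back to the route at diol 14 with the 2'E olefin.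

Further compounds
F1 | step 14 | (2E,5S,6E,10E)-1-chloro-3,7-dimethyl-11-[(2S,4S)-5,5-dimethyl-4-(triethylsilyloxy)oxolan-2-yl]dodeca-2,6,10-trien-5-yl acetate | ClC/C=C(\C)C[C@H](OC(C)=O)/C=C(\C)CC/C=C(\C)[C@@H]1C[C@H](O[Si](CC)(CC)CC)C(C)(C)O1
F2 | step 14 | (2E,5S,6E,10E)-1-(2,5-dimethoxy-3-methylphenyl)-3,7-dimethyl-11-[(2S,4S)-5,5-dimethyl-4-(triethylsilyloxy)oxolan-2-yl]dodeca-2,6,10-trien-5-yl acetate | CC(=O)O[C@H](/C=C(\C)CC/C=C(\C)[C@@H]1C[C@H](O[Si](CC)(CC)CC)C(C)(C)O1)C/C(C)=C/Cc1cc(OC)cc(C)c1OC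
F3 | step 14 | (2E,5S,6E,10E)-1-(2,5-dimethoxy-3-methylphenyl)-11-[(2S,4S)-4-hydroxy-5,5-dimethyloxolan-2-yl]-3,7-dimethyldodeca-2,6,10-trien-5-yl acetate | CC(=O)O[C@H](/C=C(\C)CC/C=C(\C)[C@@H]1C[C@H](O)C(C)(C)O1)C/C(C)=C/Cc1cc(OC)cc(C)c1OC
F4 | step 14 | (2E,5S,6E,10E)-11-[(2S,4S)-4-hydroxy-5,5-dimethyloxolan-2-yl]-3,7-dimethyl-1-(5-methyl-3,6-dioxocyclohexa-1,4-dien-1-yl)dodeca-2,6,10-trien-5-yl acetate | CC(=O)O[C@H](/C=C(\C)CC/C=C(\C)[C@@H]1C[C@H](O)C(C)(C)O1)C/C(C)=C/CC1=CC(=O)C=C(C)C1=O
F5 | step 4 | (2E,6E,8S)-3,7,11-trimethyldodeca-2,6,10-triene-1,8-diyl diacetate | CC(=O)OC/C=C(\C)CC/C=C(\C)[C@@H](OC(C)=O)CC=C(C)C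
F6 | step 4 | (2E,6E,8S)-9-[(2S)-3,3-dimethyloxiran-2-yl]-3,7-dimethylnona-2,6-diene-1,8-diyl diacetate | CC(=O)OC/C=C(\C)CC/C=C(\C)[C@@H](OC(C)=O)C[C@@H]1OC1(C)C
F7 | step 4 | (2E,6E,8S)-9-[(2S)-3,3-dimethyloxiran-2-yl]-3,7-dimethylnona-2,6-diene-1,8-diol | OC/C=C(\C)CC/C=C(\C)[C@@H](O)C[C@@H]1OC1(C)C
F8 | step 4 | (3S,5S)-5-[(2E,6E)-8-hydroxy-6-methylocta-2,6-dien-2-yl]-2,2-dimethyloxolan-3-ol | OC/C=C(\C)CC/C=C(\C)[C@@H]1C[C@H](O)C(C)(C)O1
F9 | step 4 | (2E,6E)-7-[(2S,4S)-4-hydroxy-5,5-dimethyloxolan-2-yl]-3-methylocta-2,6-dienal | O=C/C=C(\C)CC/C=C(\C)[C@@H]1C[C@H](O)C(C)(C)O1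
F10 | step 9 | (4S,5E,9E)-6-methyl-10-[(2S,4S)-5,5-dimethyl-4-(triethylsilyloxy)oxolan-2-yl]undeca-5,9-dien-1-yn-4-ol | C#CC[C@H](O)/C=C(\C)CC/C=C(\C)[C@@H]1C[C@H](O[Si](CC)(CC)CC)C(C)(C)O1
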